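## Retrosynthetic overview

1. Last bond: the CH2–C(quaternary) bond of ring B, made by gramine-type C-alkylation of dienol ester 26 with the ring A trimethylammonium salt 18 (via an aza-quinone methide).
2. Ring B (26): enzymatic hydroxylative dearomatization (FAD-dependent monooxygenase) of benzaldehyde 23, acylation with (S)-2-methylbutanoic anhydride, then removal of the formyl handle.
3. Ring A (18): the same enzymatic dearomatization on aryl ketone 13, then enol O-methylation, OMe→NH2 exchange and Mannich aminomethylation.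
4. Both arenes come from 2-methylresorcinol (Ir C–H borylation/oxidation, directed lithiations, one bromination/Suzuki methylation); both acyl groups come from tiglic acid by Ru-catalysed asymmetric hydrogenation, which sets the first stereocentre.
5. No ring is built: ring A and ring B are carried as benzene rings, dearomatized separately (ring A line first, ring B line second) and then joined.

Assumption: the SMILES is taken literally, so the ring A ketone side chain is (R)-2-methylbutanoyl and the ring B ester is (S)-2-methylbutanoate; both antipodes of the acid are therefore made.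

## Route

Step 1
Reactants: 1 tiglic acid
Product: 2 (R)-2-methylbutanoic acid
Conditions: H2 (4 atm), Ru(OAc)2[(R)-H8-BINAP] (0.5 mol %), MeOH, 20 °C
Reagents that add atoms: none
Why: Noyori-type carboxylate-directed asymmetric hydrogenation, in which the (R)-diphosphine complex adds H2 to one face of the trisubstituted alkene and sets the first stereocentre as (R).

Step 2
Reactants: 2 (R)-2-methylbutanoic acid
Product: 3 (R)-N-methoxy-N,2-dimethylbutanamide
Conditions: CDI, CH2Cl2, 0 °C to rt; then MeNH(OMe)·HCl, rt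
Reagents that add atoms: N,O-dimethylhydroxylamine hydrochloride, CNOC.Cl
Why: Weinreb amide formation through the acyl imidazolide, with no strong base present, so the α-stereocentre is not touched.

Step 3
Reactants: 1 tiglic acid
Product: 4 (S)-2-methylbutanoic acid
Conditions: H2 (4 atm), Ru(OAc)2[(S)-H8-BINAP] (0.5 mol %), MeOH, 20 °C
Reagents that add atoms: none
Why: the same asymmetric hydrogenation with the enantiomeric ligand gives the (S)-acid.

Step 4
Reactants: 4 (S)-2-methylbutanoic acid (2 equiv)
Product: 5 (S)-2-methylbutanoic anhydride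
Conditions: DCC (0.5 equiv per acid), CH2Cl2, 0 °C to rt, filter
Reagents that add atoms: (S)-2-methylbutanoic acid (second molecule of 4), CC[C@H](C)C(=O)O
Why: carbodiimide dehydration joins two molecules of 4 through the O-acylisourea to the symmetric anhydride, which does not pass through a ketene and so keeps the α-stereocentre.

Step 5
Reactants: 6 2-methylresorcinol
Product: 7 1,3-bis(methoxymethoxy)-2-methylbenzene
Conditions: NaH (2.2 equiv), MOMCl (2.2 equiv), DMF, 0 °C to rt
Reagents that add atoms: chloromethyl methyl ether, COCCl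
Why: Williamson-type O-alkylation of both phenoxides gives the bis-MOM ether, which later directs ortho-lithiation.

Step 6
Reactants: 7 1,3-bis(methoxymethoxy)-2-methylbenzene
Product: 9 3,5-bis(methoxymethoxy)-4-methylphenol, via pinacol boronate 8 (not isolated)
Conditions: [Ir(OMe)(cod)]2 (1.5 mol %), 4,4'-di-tert-butyl-2,2'-bipyridine (3 mol %), B2pin2 (1.0 equiv), THF, 80 °C; then 30% aq. H2O2, THF/H2O, 0 °C to rt
Reagents that add atoms: bis(pinacolato)diboron, CC1(C)OB(OC1(C)C)B1OC(C)(C)C(C)(C)O1 (boron of 8); hydrogen peroxide, OO (oxygen of 9)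
Why: sterically controlled Ir-catalysed C–H borylation occurs only at the one C–H with no ortho substituent (para to the methyl), and oxidation of the C–B bond gives the phenol.

Step 7
Reactants: 9 3,5-bis(methoxymethoxy)-4-methylphenol
Product: 10 5-methoxy-1,3-bis(methoxymethoxy)-2-methylbenzene
Conditions: MeI, K2CO3, acetone, 50 °C
Reagents that add atoms: iodomethane, CI
Why: Williamson O-methylation of the only free phenol fixes the position of the ring methoxy group before any dearomatization.

Step 8
Reactants: 10 5-methoxy-1,3-bis(methoxymethoxy)-2-methylbenzene; 3 (R)-N-methoxy-N,2-dimethylbutanamide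
Product: 12 (2R)-1-[6-methoxy-2,4-bis(methoxymethoxy)-3-methylphenyl]-2-methylbutan-1-one, via aryllithium 11 (not isolated)
Conditions: n-BuLi (1.1 equiv), TMEDA, THF, 0 °C; then 3, −78 °C to 0 °C; aq. NH4Cl
Reagents that add atoms: n-butyllithium, [Li]CCCC (lithium of 11)
Why: directed ortho-metalation between OMOM and OMe followed by Weinreb ketone synthesis, where the chelated tetrahedral intermediate stops over-addition and the low temperature protects the α-stereocentre.

Step 9
Reactants: 12 (2R)-1-[6-methoxy-2,4-bis(methoxymethoxy)-3-methylphenyl]-2-methylbutan-1-one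
Product: 13 (2R)-1-(2,4-dihydroxy-6-methoxy-3-methylphenyl)-2-methylbutan-1-one
Conditions: 1.25 M HCl in MeOH, rt
Reagents that add atoms: none
Why: acid-catalysed acetal exchange removes both MOM groups under conditions too mild to enolize the hindered aryl ketone.

Step 10
Reactants: 13 (2R)-1-(2,4-dihydroxy-6-methoxy-3-methylphenyl)-2-methylbutan-1-one
Product: 14 (6R)-5,6-dihydroxy-3-methoxy-6-methyl-4-[(2R)-2-methylbutanoyl]cyclohexa-2,4-dien-1-one
Conditions: FAD-dependent monooxygenase (TropB/AzaH family, (R)-selective member, cell lysate), NADP+ (cat.), phosphite dehydrogenase, Na2HPO3, air, phosphate buffer pH 8.0, 5% DMSO, 30 °C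
Reagents that add atoms: dioxygen, O=O
Why: enzymatic hydroxylative dearomatization, in which the flavin C4a-hydroperoxide delivers oxygen to the methyl-bearing carbon between the two phenolic OH groups from the single face exposed in the active site, setting the ring A carbinol as (R).

Step 11
Reactants: 14 (6R)-5,6-dihydroxy-3-methoxy-6-methyl-4-[(2R)-2-methylbutanoyl]cyclohexa-2,4-dien-1-one
Product: 15 (6R)-6-hydroxy-3,5-dimethoxy-6-methyl-4-[(2R)-2-methylbutanoyl]cyclohexa-2,4-dien-1-one
Conditions: CH2N2, Et2O, 0 °C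
Reagents that add atoms: diazomethane, C=[N+]=[N-]
Why: O-methylation of the acidic chelated enol by diazomethane in a non-polar solvent, where the tight ion pair should collapse at the oxygen that carried the proton; the tertiary alcohol does not react and any regioisomeric enol ether is removed by chromatography.

Step 12
Reactants: 15 (6R)-6-hydroxy-3,5-dimethoxy-6-methyl-4-[(2R)-2-methylbutanoyl]cyclohexa-2,4-dien-1-one
Product: 16 (6R)-5-amino-6-hydroxy-3-methoxy-6-methyl-4-[(2R)-2-methylbutanoyl]cyclohexa-2,4-dien-1-one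
Conditions: NH3 (7 M in MeOH, 3 equiv), 0 °C to rt
Reagents that add atoms: ammonia, N
Why: vinylogous addition–elimination (conjugate addition of ammonia, loss of methanol) at C-5, the only methoxy carbon activated by both the side-chain ketone and the ring ketone, which gives the chelated vinylogous amide.

Step 13
Reactants: 16 (6R)-5-amino-6-hydroxy-3-methoxy-6-methyl-4-[(2R)-2-methylbutanoyl]cyclohexa-2,4-dien-1-one
Product: 17 (6R)-5-amino-2-[(dimethylamino)methyl]-6-hydroxy-3-methoxy-6-methyl-4-[(2R)-2-methylbutanoyl]cyclohexa-2,4-dien-1-one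
Conditions: Eschenmoser's salt (1.2 equiv), CH2Cl2/MeCN, rt; then sat. aq. NaHCO3
Reagents that add atoms: N,N-dimethylmethyleneiminium iodide, C=[N+](C)C.[I-]
Why: Mannich reaction at C-2, the only ring C–H, which is nucleophilic as the terminus of the push–pull dienamine and the β-carbon of the enol ether.

Step 14
Reactants: 17 (6R)-5-amino-2-[(dimethylamino)methyl]-6-hydroxy-3-methoxy-6-methyl-4-[(2R)-2-methylbutanoyl]cyclohexa-2,4-dien-1-one
Product: 18 {(5R)-4-amino-5-hydroxy-2-methoxy-5-methyl-3-[(2R)-2-methylbutanoyl]-6-oxocyclohexa-1,3-dien-1-yl}-N,N,N-trimethylmethanaminium iodide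
Conditions: MeI (5 equiv), acetone, rt, dark; collect the precipitate
Reagents that add atoms: iodomethane, CI
Why: Menshutkin quaternization of the only basic nitrogen (the vinylogous amide NH2 is not nucleophilic) turns the amine into a leaving group.

Step 15
Reactants: 10 5-methoxy-1,3-bis(methoxymethoxy)-2-methylbenzene
Product: 19 2-bromo-1-methoxy-3,5-bis(methoxymethoxy)-4-methylbenzene
Conditions: NBS (1.0 equiv), DMF, −10 °C to 0 °C, dark
Reagents that add atoms: N-bromosuccinimide, O=C1CCC(=O)N1Br
Why: electrophilic aromatic bromination of the electron-rich arene, in which the two free ring positions are equivalent by symmetry so that monobromination gives one regioisomer, and the acid-free medium keeps the MOM acetals.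

Step 16
Reactants: 19 2-bromo-1-methoxy-3,5-bis(methoxymethoxy)-4-methylbenzene
Product: 20 1-methoxy-3,5-bis(methoxymethoxy)-2,4-dimethylbenzene
Conditions: MeB(OH)2 (2.0 equiv), Pd(OAc)2 (3 mol %), SPhos (6 mol %), K3PO4 (3 equiv), toluene/H2O (10:1), 100 °C
Reagents that add atoms: methylboronic acid, CB(O)O
Why: Suzuki–Miyaura cross-coupling, in which the bulky electron-rich biaryl phosphine lets zerovalent palladium insert into the hindered C–Br bond and installs the second ring methyl next to the methoxy group.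

Step 17
Reactants: 20 1-methoxy-3,5-bis(methoxymethoxy)-2,4-dimethylbenzene
Product: 22 2-methoxy-4,6-bis(methoxymethoxy)-3,5-dimethylbenzaldehyde, via aryllithium 21 (not isolated)
Conditions: n-BuLi (1.2 equiv), TMEDA, THF, 0 °C; then DMF, −78 °C to rt; aq. NH4Cl
Reagents that add atoms: n-butyllithium, [Li]CCCC (lithium of 21); N,N-dimethylformamide, CN(C)C=O
Why: directed ortho-metalation at the last ring C–H (between OMe and OMOM) and formylation with DMF (Bouveault-type).

Step 18
Reactants: 22 2-methoxy-4,6-bis(methoxymethoxy)-3,5-dimethylbenzaldehyde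
Product: 23 2,4-dihydroxy-6-methoxy-3,5-dimethylbenzaldehyde
Conditions: 3 M aq. HCl, THF, 40 °C
Reagents that add atoms: none
Why: acid hydrolysis of the two MOM acetals; aqueous conditions keep the aldehyde free of acetal.

Step 19
Reactants: 23 2,4-dihydroxy-6-methoxy-3,5-dimethylbenzaldehyde
Product: 24 (3R)-2,3-dihydroxy-6-methoxy-3,5-dimethyl-4-oxocyclohexa-1,5-diene-1-carbaldehyde
Conditions: FAD-dependent monooxygenase (same (R)-selective TropB/AzaH-family enzyme), NADP+ (cat.), phosphite dehydrogenase, Na2HPO3, air, phosphate buffer pH 8.0, 5% DMSO, 30 °C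
Reagents that add atoms: dioxygen, O=O
Why: the same enzymatic hydroxylative dearomatization on a close analogue of the native 3-methylorcinaldehyde substrate sets the ring B carbinol, with the same facial sense relative to the carbonyl handle as in step 10.

Step 20
Reactants: 24 (3R)-2,3-dihydroxy-6-methoxy-3,5-dimethyl-4-oxocyclohexa-1,5-diene-1-carbaldehyde; 5 (S)-2-methylbutanoic anhydride
Product: 25 (1R)-5-formyl-6-hydroxy-4-methoxy-1,3-dimethyl-2-oxocyclohexa-3,5-dien-1-yl (2S)-2-methylbutanoate
Conditions: 5 (3 equiv), DMAP (0.2 equiv), pyridine, CH2Cl2, 0 °C to rt; MeOH quench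
Reagents that add atoms: none
Why: DMAP-catalysed acylation of the tertiary α-ketol (as in acetylation of o-quinols), in which the carbinol C–O bond is not broken and any labile enol ester is cleaved by the methanol quench.

Step 21
Reactants: 25 (1R)-5-formyl-6-hydroxy-4-methoxy-1,3-dimethyl-2-oxocyclohexa-3,5-dien-1-yl (2S)-2-methylbutanoate
Product: 26 (1S)-2-hydroxy-4-methoxy-1,3-dimethyl-6-oxocyclohexa-2,4-dien-1-yl (2S)-2-methylbutanoate
Conditions: MeOH, PPTS (5 mol %), 50 °C
Reagents that add atoms: none
Why: retro-Claisen deformylation by methanolysis, which expels the stabilized vinylogous-acid enol and in which exchange of the ring OMe with the solvent is degenerate; the 1R to 1S change is only a CIP consequence of the tautomer drawn.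

Step 22
Reactants: 18 {(5R)-4-amino-5-hydroxy-2-methoxy-5-methyl-3-[(2R)-2-methylbutanoyl]-6-oxocyclohexa-1,3-dien-1-yl}-N,N,N-trimethylmethanaminium iodide; 26 (1S)-2-hydroxy-4-methoxy-1,3-dimethyl-6-oxocyclohexa-2,4-dien-1-yl (2S)-2-methylbutanoate
Product: 28 (1R,3R)-3-({(5R)-4-amino-5-hydroxy-2-methoxy-5-methyl-3-[(2R)-2-methylbutanoyl]-6-oxocyclohexa-1,3-dien-1-yl}methyl)-4-methoxy-1,3-dimethyl-2,6-dioxocyclohex-4-en-1-yl (2S)-2-methylbutanoate (CNP0537128.1), via aza-quinone methide 27 (not isolated)
Conditions: NaHCO3 (1.2 equiv), DMF, 0 °C to rt; the acidic regioisomer is removed by a bicarbonate wash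
Reagents that add atoms: none
Why: gramine-type elimination–addition in which loss of NMe3 gives aza-quinone methide 27 and the sodium dienolate of 26 adds in a Michael reaction through its methyl-bearing C-3, expected to attack from the face opposite the 2-methylbutanoyloxy group that overhangs the ring, which gives the (3R) quaternary centre trans to the ester.

## Compound list

1 | tiglic acid, (E)-2-methylbut-2-enoic acid | C/C=C(\C)C(=O)O | starting material
2 | (R)-2-methylbutanoic acid | CC[C@@H](C)C(=O)O | intermediate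
3 | (R)-N-methoxy-N,2-dimethylbutanamide | CC[C@@H](C)C(=O)N(C)OC | intermediate
4 | (S)-2-methylbutanoic acid | CC[C@H](C)C(=O)O | intermediate
5 | (S)-2-methylbutanoic anhydride (both centres S) | CC[C@H](C)C(=O)OC(=O)[C@@H](C)CC | intermediate
6 | 2-methylresorcinol (2-methylbenzene-1,3-diol) | Cc1c(O)cccc1O | starting material
7 | 1,3-bis(methoxymethoxy)-2-methylbenzene | COCOc1cccc(OCOC)c1C | intermediate
8 | 2-[3,5-bis(methoxymethoxy)-4-methylphenyl]-4,4,5,5-tetramethyl-1,3,2-dioxaborolane | COCOc1cc(B2OC(C)(C)C(C)(C)O2)cc(OCOC)c1C | intermediate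
9 | 3,5-bis(methoxymethoxy)-4-methylphenol | COCOc1cc(O)cc(OCOC)c1C | intermediate
10 | 5-methoxy-1,3-bis(methoxymethoxy)-2-methylbenzene | COCOc1cc(OC)cc(OCOC)c1C | intermediate
11 | [6-methoxy-2,4-bis(methoxymethoxy)-3-methylphenyl]lithium | [Li]c1c(OC)cc(OCOC)c(C)c1OCOC | intermediate
12 | (2R)-1-[6-methoxy-2,4-bis(methoxymethoxy)-3-methylphenyl]-2-methylbutan-1-one | CC[C@@H](C)C(=O)c1c(OC)cc(OCOC)c(C)c1OCOC | intermediate
13 | (2R)-1-(2,4-dihydroxy-6-methoxy-3-methylphenyl)-2-methylbutan-1-one | CC[C@@H](C)C(=O)c1c(OC)cc(O)c(C)c1O | intermediate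
14 | (6R)-5,6-dihydroxy-3-methoxy-6-methyl-4-[(2R)-2-methylbutanoyl]cyclohexa-2,4-dien-1-one | CC[C@@H](C)C(=O)C1=C(O)[C@@](C)(O)C(=O)C=C1OC | intermediate
15 | (6R)-6-hydroxy-3,5-dimethoxy-6-methyl-4-[(2R)-2-methylbutanoyl]cyclohexa-2,4-dien-1-one | CC[C@@H](C)C(=O)C1=C(OC)[C@@](C)(O)C(=O)C=C1OC | intermediate
16 | (6R)-5-amino-6-hydroxy-3-methoxy-6-methyl-4-[(2R)-2-methylbutanoyl]cyclohexa-2,4-dien-1-one | CC[C@@H](C)C(=O)C1=C(N)[C@@](C)(O)C(=O)C=C1OC | intermediate
17 | (6R)-5-amino-2-[(dimethylamino)methyl]-6-hydroxy-3-methoxy-6-methyl-4-[(2R)-2-methylbutanoyl]cyclohexa-2,4-dien-1-one | CC[C@@H](C)C(=O)C1=C(N)[C@@](C)(O)C(=O)C(CN(C)C)=C1OC | intermediate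
18 | {(5R)-4-amino-5-hydroxy-2-methoxy-5-methyl-3-[(2R)-2-methylbutanoyl]-6-oxocyclohexa-1,3-dien-1-yl}-N,N,N-trimethylmethanaminium iodide | CC[C@@H](C)C(=O)C1=C(N)[C@@](C)(O)C(=O)C(C[N+](C)(C)C)=C1OC.[I-] | intermediate
19 | 2-bromo-1-methoxy-3,5-bis(methoxymethoxy)-4-methylbenzene | COCOc1cc(OC)c(Br)c(OCOC)c1C | intermediate
20 | 1-methoxy-3,5-bis(methoxymethoxy)-2,4-dimethylbenzene | COCOc1cc(OC)c(C)c(OCOC)c1C | intermediate
21 | [2-methoxy-4,6-bis(methoxymethoxy)-3,5-dimethylphenyl]lithium | [Li]c1c(OC)c(C)c(OCOC)c(C)c1OCOC | intermediate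
22 | 2-methoxy-4,6-bis(methoxymethoxy)-3,5-dimethylbenzaldehyde | O=Cc1c(OC)c(C)c(OCOC)c(C)c1OCOC | intermediate
23 | 2,4-dihydroxy-6-methoxy-3,5-dimethylbenzaldehyde | O=Cc1c(OC)c(C)c(O)c(C)c1O | intermediate
24 | (3R)-2,3-dihydroxy-6-methoxy-3,5-dimethyl-4-oxocyclohexa-1,5-diene-1-carbaldehyde | O=CC1=C(O)[C@@](C)(O)C(=O)C(C)=C1OC | intermediate
25 | (1R)-5-formyl-6-hydroxy-4-methoxy-1,3-dimethyl-2-oxocyclohexa-3,5-dien-1-yl (2S)-2-methylbutanoate | O=CC1=C(O)[C@@](C)(OC(=O)[C@@H](C)CC)C(=O)C(C)=C1OC | intermediate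
26 | (1S)-2-hydroxy-4-methoxy-1,3-dimethyl-6-oxocyclohexa-2,4-dien-1-yl (2S)-2-methylbutanoate (wasabidienone A constitution) | COC1=CC(=O)[C@@](C)(OC(=O)[C@@H](C)CC)C(O)=C1C | intermediate
27 | (6R)-6-hydroxy-5-imino-3-methoxy-6-methyl-2-methylidene-4-[(2R)-2-methylbutanoyl]cyclohex-3-en-1-one (aza-quinone methide) | CC[C@@H](C)C(=O)C1=C(OC)C(=C)C(=O)[C@](C)(O)C1=N | intermediate
28 | (1R,3R)-3-({(5R)-4-amino-5-hydroxy-2-methoxy-5-methyl-3-[(2R)-2-methylbutanoyl]-6-oxocyclohexa-1,3-dien-1-yl}methyl)-4-methoxy-1,3-dimethyl-2,6-dioxocyclohex-4-en-1-yl (2S)-2-methylbutanoate | CC[C@@H](C)C(=O)C1=C(N)[C@@](C)(O)C(=O)C(C[C@@]2(C)C(=O)[C@](C)(OC(=O)[C@@H](C)CC)C(=O)C=C2OC)=C1OC | target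

## Step count and risks

Total step count: 22. Longest linear sequence: 11 steps (6 → 7 → 9 → 10 → 12 → 13 → 14 → 15 → 16 → 17 → 18 → 28, steps 5–14 and 22; the ring B line, steps 5–7 and 15–22, is equally long).

Most likely to fail, first: step 22. The dienolate of 26 has a second carbon terminus (the unsubstituted C-5) that is less hindered, and the facial preference at C-3 is argued from conformation, not demonstrated. The fallback sets out from 25 and 18. Compound 25 still carries the formyl group on that second carbon, so only the methyl-bearing carbon can be alkylated. The same NaHCO3/DMF alkylation gives (1S,3R)-3-({(5R)-4-amino-5-hydroxy-2-methoxy-5-methyl-3-[(2R)-2-methylbutanoyl]-6-oxocyclohexa-1,3-dien-1-yl}methyl)-5-formyl-4-methoxy-1,3-dimethyl-2,6-dioxocyclohex-4-en-1-yl (2S)-2-methylbutanoate F1. Its spatial arrangement is that of 28; the 1S descriptor arises only because the formyl group changes the CIP ranking. Stoichiometric RhCl(PPh3)3 in toluene at 90 °C (Tsuji–Wilkinson decarbonylation of the vinylogous enal) then removes the formyl group, and the fallback comes back to the route at 28.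

Second: step 11. Diazomethane may methylate the other enol oxygen (the one para to the acyl carbon) and give a regioisomeric dienone. The fallback sets out from 13 and fixes the methyl ether on the arene. BnBr/K2CO3 in acetone benzylates the free, non-chelated 4-OH to give (2R)-1-[4-(benzyloxy)-2-hydroxy-6-methoxy-3-methylphenyl]-2-methylbutan-1-one F2. MeI/K2CO3 in DMF methylates the chelated 2-OH to give (2R)-1-[4-(benzyloxy)-2,6-dimethoxy-3-methylphenyl]-2-methylbutan-1-one F3. H2 over 10% Pd/C in EtOAc gives (2R)-1-(4-hydroxy-2,6-dimethoxy-3-methylphenyl)-2-methylbutan-1-one F4. A catalytic asymmetric hydroxylative phenol dearomatization (C2-symmetric chiral aryl iodide, mCPBA, hypervalent-iodine oxygen transfer to the methyl-bearing ortho carbon) then gives 15, where the fallback comes back to the route, bypassing 14.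

Third: step 21. Methanolytic deformylation of the strongly chelated tricarbonyl may be slow. The fallback sets out from 25 and removes the carbon oxidatively. Pinnick oxidation (NaClO2, NaH2PO4, 2-methyl-2-butene, t-BuOH/H2O, rt) gives (3R)-2-hydroxy-6-methoxy-3,5-dimethyl-3-{[(2S)-2-methylbutanoyl]oxy}-4-oxocyclohexa-1,5-diene-1-carboxylic acid F5. This β-keto acid decarboxylates on warming to 40 °C and comes back to the route at 26.

## Further compounds

F1 | step 22 | (1S,3R)-3-({(5R)-4-amino-5-hydroxy-2-methoxy-5-methyl-3-[(2R)-2-methylbutanoyl]-6-oxocyclohexa-1,3-dien-1-yl}methyl)-5-formyl-4-methoxy-1,3-dimethyl-2,6-dioxocyclohex-4-en-1-yl (2S)-2-methylbutanoate | CC[C@@H](C)C(=O)C1=C(N)[C@@](C)(O)C(=O)C(C[C@@]2(C)C(=O)[C@](C)(OC(=O)[C@@H](C)CC)C(=O)C(C=O)=C2OC)=C1OC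
F2 | step 11 | (2R)-1-[4-(benzyloxy)-2-hydroxy-6-methoxy-3-methylphenyl]-2-methylbutan-1-one | CC[C@@H](C)C(=O)c1c(O)c(C)c(OCc2ccccc2)cc1OC
F3 | step 11 | (2R)-1-[4-(benzyloxy)-2,6-dimethoxy-3-methylphenyl]-2-methylbutan-1-one | CC[C@@H](C)C(=O)c1c(OC)c(C)c(OCc2ccccc2)cc1OC
F4 | step 11 | (2R)-1-(4-hydroxy-2,6-dimethoxy-3-methylphenyl)-2-methylbutan-1-one | CC[C@@H](C)C(=O)c1c(OC)c(C)c(O)cc1OC
F5 | step 21 | (3R)-2-hydroxy-6-methoxy-3,5-dimethyl-3-{[(2S)-2-methylbutanoyl]oxy}-4-oxocyclohexa-1,5-diene-1-carboxylic acid | O=C(O)C1=C(O)[C@@](C)(OC(=O)[C@@H](C)CC)C(=O)C(C)=C1OC
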